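Ring A is made last. Its O1–C5 bond and C3=C4 alkene are disconnected to an open-chain prenyl ketone, exploiting the fact that the dihydrofuran (O1, C2, C3, C4, C5) is the cyclic enol ether of a β-ketoaldehyde: O1 is the ketone oxygen and C5 the CMe2 carbon of a prenyl group. In one operation a selenium electrophile closes O1–C5 across the prenyl alkene and oxidative loss of selenium creates C3=C4, delivering the formyl-substituted alkylidene dihydrofuran. The precursor is a prenyl β-ketoaldehyde that already carries both methine stereocentres (set on a δ-lactone), the methylidene side chain, a fluoride- or MgBr2-labile SEM ester and two dioxolanes.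

Key step: step 8

Remark: the acid is carried as its [2-(trimethylsilyl)ethoxy]methyl (SEM) ester, because this ester can be put on by alkylating the carboxylate released on lactone opening (no acid activation, hence no relactonisation) and taken off without base.
Remark: compounds 1, 2, 4, 5 and 14 are taken as commercial; 18 is a mixture at its dicarbonyl carbon and is largely enolised (drawn as the dicarbonyl tautomer); the sense of induction in step 1 is fixed by the choice of ligand enantiomer.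

Step 1
Reactants: 1 5,6-dihydro-2H-pyran-2-one; 2 (1,3-dioxolan-2-ylmethyl)magnesium bromide (0.5 M in THF)
Product: 3 (4S)-4-(1,3-dioxolan-2-ylmethyl)oxan-2-one
Conditions: CuBr·SMe2 (5 mol%), Rev-Josiphos (6 mol%, enantiomer that gives 4S), t-BuOMe, −78 °C; aq. NH4Cl
Reagents that add atoms: none
Why: Copper-catalysed asymmetric conjugate addition of a Grignard reagent to an α,β-unsaturated δ-lactone is established for alkyl Grignard reagents, and the chiral ferrocenyl diphosphine–copper complex selects one face of C4 and so sets the 4S centre.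

Step 2
Reactants: 4 2-(2-bromoethyl)-2-methyl-1,3-dioxolane; 5 2,3-dibromoprop-1-ene
Product: 7 2-(4-bromopent-4-en-1-yl)-2-methyl-1,3-dioxolane, via ketal Grignard reagent 6 (not isolated)
Conditions: Mg, THF, 25 °C; then 5, CuI (5 mol%), 0 °C
Reagents that add atoms: none
Why: Grignard formation followed by copper-catalysed allylic substitution at the CH2Br carbon of 5 (the vinylic bromide is inert) is the standard way to 2-bromoalk-1-enes, and no stereocentre is formed.

Step 3
Reactants: 3 (4S)-4-(1,3-dioxolan-2-ylmethyl)oxan-2-one; 7 2-(4-bromopent-4-en-1-yl)-2-methyl-1,3-dioxolane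
Product: 10 (3R,4S)-4-(1,3-dioxolan-2-ylmethyl)-3-[5-(2-methyl-1,3-dioxolan-2-yl)pent-1-en-2-yl]oxan-2-one, via lithium enolate 8 (not isolated), via chlorozinc enolate 9 (not isolated)
Conditions: LiN(SiMe3)2, THF, −78 °C; ZnCl2, −78 → 0 °C; 7, Pd2(dba)3 (2.5 mol%), P(t-Bu)3 (6 mol%), rt
Reagents that add atoms: none
Why: Palladium-catalysed coupling of a zinc ester enolate with an alkenyl bromide (Negishi-type enolate alkenylation) should install the methylidene-bearing side chain directly, the weakly basic zinc enolate sparing the more acidic product, and the alkenyl group is delivered to C3 on the face opposite the C4 substituent, which sets 3R (3,4-trans).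

Step 4
Reactants: 10 (3R,4S)-4-(1,3-dioxolan-2-ylmethyl)-3-[5-(2-methyl-1,3-dioxolan-2-yl)pent-1-en-2-yl]oxan-2-one
Product: 12 SEM (2R,3S)-3-(1,3-dioxolan-2-ylmethyl)-5-hydroxy-2-[5-(2-methyl-1,3-dioxolan-2-yl)pent-1-en-2-yl]pentanoate, via potassium hydroxy carboxylate 11 (not isolated)
Conditions: KOH (1.05 equiv), THF/H2O, 0 °C; evaporate; SEMCl, DMF, 0 °C
Reagents that add atoms: potassium hydroxide, [K+].[OH-]; 2-(trimethylsilyl)ethoxymethyl chloride (SEMCl), C[Si](C)(C)CCOCCl
Why: Saponification of the δ-lactone is much faster than removal of the C3 proton, and esterification by O-alkylation of the carboxylate with the reactive alkoxymethyl chloride leaves the primary alcohol free and both stereocentres untouched.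

Step 5
Reactants: 12 SEM (2R,3S)-3-(1,3-dioxolan-2-ylmethyl)-5-hydroxy-2-[5-(2-methyl-1,3-dioxolan-2-yl)pent-1-en-2-yl]pentanoate
Product: 13 SEM (2R,3S)-3-(1,3-dioxolan-2-ylmethyl)-2-[5-(2-methyl-1,3-dioxolan-2-yl)pent-1-en-2-yl]-5-oxopentanoate
Conditions: Dess–Martin periodinane, pyridine, CH2Cl2, 0 °C → rt
Reagents that add atoms: none
Why: Dess–Martin oxidation turns the primary alcohol into the aldehyde under buffered, non-epimerising conditions and, done at once on crude 12, forestalls relactonisation.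

Step 6
Reactants: 14 4-methylpent-3-enoic acid
Product: 15 4-methylpent-3-enoyl chloride
Conditions: (COCl)2, DMF (cat.), CH2Cl2, 0 °C → rt; evaporate, use crude
Reagents that add atoms: oxalyl chloride, O=C(Cl)C(=O)Cl
Why: Acid chloride formation through the chloroiminium (Vilsmeier-type) activator proceeds at low temperature without base, so the β,γ-alkene should stay in place.

Step 7
Reactants: 13 SEM (2R,3S)-3-(1,3-dioxolan-2-ylmethyl)-2-[5-(2-methyl-1,3-dioxolan-2-yl)pent-1-en-2-yl]-5-oxopentanoate; 15 4-methylpent-3-enoyl chloride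
Product: 18 SEM (2R,3R)-3-(1,3-dioxolan-2-ylmethyl)-4-formyl-8-methyl-2-[5-(2-methyl-1,3-dioxolan-2-yl)pent-1-en-2-yl]-5-oxonon-7-enoate, via morpholine enamine 16 (not isolated), via acylated enaminone 17 (not isolated)
Conditions: morpholine, 4 Å MS, CH2Cl2, rt; evaporate; 15, Et3N, CH2Cl2, −20 → 0 °C; then AcOH/NaOAc buffer (pH ≈ 4.5), THF/H2O, rt
Reagents that add atoms: water, O
Why: Stork enamine acylation of an aldehyde enamine forms the C4–acyl bond without any base strong enough to touch the C2–H, buffered hydrolysis of the vinylogous amide releases the enolised β-ketoaldehyde, and the new dicarbonyl carbon is left as a mixture because it becomes sp2 in step 8.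

Step 8
Reactants: 18 SEM (2R,3R)-3-(1,3-dioxolan-2-ylmethyl)-4-formyl-8-methyl-2-[5-(2-methyl-1,3-dioxolan-2-yl)pent-1-en-2-yl]-5-oxonon-7-enoate
Product: 21 SEM (2R,3S)-3-[(1E)-1-(5,5-dimethylfuran-2(5H)-ylidene)-2-oxoethyl]-4-(1,3-dioxolan-2-yl)-2-[5-(2-methyl-1,3-dioxolan-2-yl)pent-1-en-2-yl]butanoate, via cyclic selenide 19 (not isolated), via selenoxide 20 (not isolated)
Conditions: N-(phenylseleno)phthalimide (1.1 equiv), PPTS (0.1 equiv), CH2Cl2, 0 °C → rt; then mCPBA (1.05 equiv), −78 °C; i-Pr2NH, −78 °C → rt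
Reagents that add atoms: none
Why: N-(Phenylseleno)phthalimide, activated by PPTS, forms a seleniranium ion on the prenyl alkene of enolised 18, and the ketone-derived oxygen (O1) opens it at the tertiary carbon C5, placing selenium on C4 and closing ring A; mCPBA then gives selenoxide 20, whose syn-elimination can only use a C3 hydrogen (C5 is quaternary) and so forms C3=C4. The closest known reaction type is the phenylselenoetherification of alkenyl β-dicarbonyl compounds and of β,γ-unsaturated ketones through their enol oxygen, followed by selenoxide elimination. Ring A is closed in the 5-endo-trig mode, which the Markovnikov preference for the tertiary terminus of the seleniranium ion makes favourable. No stereocentre is created in 21 (the selenium-bearing C4 of 19 is transient), and the exocyclic alkene is expected to settle as the E isomer because the push–pull C=C bond rotates easily and places the branched side-chain carbon next to O1 instead of next to the ring C3–H. The step needs O- over C-cyclisation, the ketone oxygen over the formyl oxygen and the prenyl over the methylidene alkene: carbon attack would build a five-membered ring with two adjacent quaternary centres, the formyl oxygen could only close a seven-membered (endo) or an anti-Markovnikov six-membered ring, and the trisubstituted alkene is the more nucleophilic one and the only one with a well-placed internal nucleophile. Seleniranium formation and any C-selenenylation of the dicarbonyl carbon are reversible, so both should funnel into the cyclised selenide.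

Step 9
Reactants: 21 SEM (2R,3S)-3-[(1E)-1-(5,5-dimethylfuran-2(5H)-ylidene)-2-oxoethyl]-4-(1,3-dioxolan-2-yl)-2-[5-(2-methyl-1,3-dioxolan-2-yl)pent-1-en-2-yl]butanoate
Product: 22 (2R,3S)-3-[(1E)-1-(5,5-dimethylfuran-2(5H)-ylidene)-2-oxoethyl]-4-(1,3-dioxolan-2-yl)-2-[5-(2-methyl-1,3-dioxolan-2-yl)pent-1-en-2-yl]butanoic acid
Conditions: MgBr2·OEt2, CH2Cl2, 0 °C → rt; aq. work-up
Reagents that add atoms: none
Why: Chelation-assisted Lewis acid cleavage of the alkoxymethyl (acylal-type) ester by MgBr2 is a known base-free deprotection of SEM esters and should leave the dioxolanes, the enal and the C2–H alone.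

Step 10
Reactants: 22 (2R,3S)-3-[(1E)-1-(5,5-dimethylfuran-2(5H)-ylidene)-2-oxoethyl]-4-(1,3-dioxolan-2-yl)-2-[5-(2-methyl-1,3-dioxolan-2-yl)pent-1-en-2-yl]butanoic acid
Product: 23 (2R,3S)-3-[(1E)-1-(5,5-dimethylfuran-2(5H)-ylidene)-2-oxoethyl]-5-oxo-2-(6-oxohept-1-en-2-yl)pentanoic acid
Conditions: 1 M HCl, THF, 0 °C → rt
Reagents that add atoms: water, O
Why: Acid-catalysed acetal hydrolysis frees the aldehyde and the methyl ketone, and the vinylogous formate of ring A, being far less basic than an acetal oxygen, should survive the dilute acid.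

Compound list (SEM = [2-(trimethylsilyl)ethoxy]methyl)
1 | 5,6-dihydro-2H-pyran-2-one | O=C1C=CCCO1 | starting material
2 | (1,3-dioxolan-2-ylmethyl)magnesium bromide | Br[Mg]CC1OCCO1 | starting material
3 | (4S)-4-(1,3-dioxolan-2-ylmethyl)oxan-2-one | O=C1OCC[C@@H](CC2OCCO2)C1 | intermediate
4 | 2-(2-bromoethyl)-2-methyl-1,3-dioxolane | CC1(CCBr)OCCO1 | starting material
5 | 2,3-dibromoprop-1-ene | C=C(Br)CBr | starting material
6 | [2-(2-methyl-1,3-dioxolan-2-yl)ethyl]magnesium bromide | CC1(CC[Mg]Br)OCCO1 | intermediate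
7 | 2-(4-bromopent-4-en-1-yl)-2-methyl-1,3-dioxolane | C=C(Br)CCCC1(C)OCCO1 | intermediate
8 | lithium (4S)-4-(1,3-dioxolan-2-ylmethyl)-3,4-dihydro-2H-pyran-6-olate | [Li+].[O-]C1=C[C@H](CC2OCCO2)CCO1 | intermediate
9 | chloro{[(4S)-4-(1,3-dioxolan-2-ylmethyl)-3,4-dihydro-2H-pyran-6-yl]oxy}zinc | Cl[Zn]OC1=C[C@H](CC2OCCO2)CCO1 | intermediate
10 | (3R,4S)-4-(1,3-dioxolan-2-ylmethyl)-3-[5-(2-methyl-1,3-dioxolan-2-yl)pent-1-en-2-yl]oxan-2-one (3,4-trans) | C=C(CCCC1(C)OCCO1)[C@@H]2C(=O)OCC[C@H]2CC3OCCO3 | intermediate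
11 | potassium (2R,3S)-3-(1,3-dioxolan-2-ylmethyl)-5-hydroxy-2-[5-(2-methyl-1,3-dioxolan-2-yl)pent-1-en-2-yl]pentanoate | [K+].C=C(CCCC1(C)OCCO1)[C@H](C(=O)[O-])[C@H](CC2OCCO2)CCO | intermediate
12 | SEM (2R,3S)-3-(1,3-dioxolan-2-ylmethyl)-5-hydroxy-2-[5-(2-methyl-1,3-dioxolan-2-yl)pent-1-en-2-yl]pentanoate | C=C(CCCC1(C)OCCO1)[C@H](C(=O)OCOCC[Si](C)(C)C)[C@H](CC2OCCO2)CCO | intermediate
13 | SEM (2R,3S)-3-(1,3-dioxolan-2-ylmethyl)-2-[5-(2-methyl-1,3-dioxolan-2-yl)pent-1-en-2-yl]-5-oxopentanoate | C=C(CCCC1(C)OCCO1)[C@H](C(=O)OCOCC[Si](C)(C)C)[C@H](CC2OCCO2)CC=O | intermediate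
14 | 4-methylpent-3-enoic acid | CC(C)=CCC(=O)O | starting material
15 | 4-methylpent-3-enoyl chloride | CC(C)=CCC(Cl)=O | intermediate
16 | SEM (2R,3R,4E)-3-(1,3-dioxolan-2-ylmethyl)-2-[5-(2-methyl-1,3-dioxolan-2-yl)pent-1-en-2-yl]-5-(morpholin-4-yl)pent-4-enoate | C=C(CCCC1(C)OCCO1)[C@H](C(=O)OCOCC[Si](C)(C)C)[C@H](CC2OCCO2)/C=C/N3CCOCC3 | intermediate
17 | SEM (2R,3S)-3-(1,3-dioxolan-2-ylmethyl)-8-methyl-2-[5-(2-methyl-1,3-dioxolan-2-yl)pent-1-en-2-yl]-4-(morpholin-4-ylmethylidene)-5-oxonon-7-enoate (enaminone, C=C geometry not defined) | C=C(CCCC1(C)OCCO1)[C@H](C(=O)OCOCC[Si](C)(C)C)[C@H](CC2OCCO2)C(C(=O)CC=C(C)C)=CN3CCOCC3 | intermediate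
18 | SEM (2R,3R)-3-(1,3-dioxolan-2-ylmethyl)-4-formyl-8-methyl-2-[5-(2-methyl-1,3-dioxolan-2-yl)pent-1-en-2-yl]-5-oxonon-7-enoate (mixture at C4, enolised) | C=C(CCCC1(C)OCCO1)[C@H](C(=O)OCOCC[Si](C)(C)C)[C@H](CC2OCCO2)C(C=O)C(=O)CC=C(C)C | intermediate
19 | SEM (2R,3S)-3-{1-[5,5-dimethyl-4-(phenylselanyl)oxolan-2-ylidene]-2-oxoethyl}-4-(1,3-dioxolan-2-yl)-2-[5-(2-methyl-1,3-dioxolan-2-yl)pent-1-en-2-yl]butanoate (mixture at the selenium-bearing carbon) | C=C(CCCC1(C)OCCO1)[C@H](C(=O)OCOCC[Si](C)(C)C)[C@H](CC2OCCO2)C(C=O)=C3CC([Se]c4ccccc4)C(C)(C)O3 | intermediate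
20 | SEM (2R,3S)-3-{1-[4-(benzeneseleninyl)-5,5-dimethyloxolan-2-ylidene]-2-oxoethyl}-4-(1,3-dioxolan-2-yl)-2-[5-(2-methyl-1,3-dioxolan-2-yl)pent-1-en-2-yl]butanoate | C=C(CCCC1(C)OCCO1)[C@H](C(=O)OCOCC[Si](C)(C)C)[C@H](CC2OCCO2)C(C=O)=C3CC([Se](=O)c4ccccc4)C(C)(C)O3 | intermediate
21 | SEM (2R,3S)-3-[(1E)-1-(5,5-dimethylfuran-2(5H)-ylidene)-2-oxoethyl]-4-(1,3-dioxolan-2-yl)-2-[5-(2-methyl-1,3-dioxolan-2-yl)pent-1-en-2-yl]butanoate | C=C(CCCC1(C)OCCO1)[C@H](C(=O)OCOCC[Si](C)(C)C)[C@H](CC2OCCO2)/C(C=O)=C3/C=CC(C)(C)O3 | intermediate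
22 | (2R,3S)-3-[(1E)-1-(5,5-dimethylfuran-2(5H)-ylidene)-2-oxoethyl]-4-(1,3-dioxolan-2-yl)-2-[5-(2-methyl-1,3-dioxolan-2-yl)pent-1-en-2-yl]butanoic acid | C=C(CCCC1(C)OCCO1)[C@H](C(=O)O)[C@H](CC2OCCO2)/C(C=O)=C3/C=CC(C)(C)O3 | intermediate
23 | (2R,3S)-3-[(1E)-1-(5,5-dimethylfuran-2(5H)-ylidene)-2-oxoethyl]-5-oxo-2-(6-oxohept-1-en-2-yl)pentanoic acid (CNP0150297.1) | C=C(CCCC(C)=O)[C@H](C(=O)O)[C@H](CC=O)/C(C=O)=C1/C=CC(C)(C)O1 | target

Total step count: 10. Longest linear sequence: 8 steps (steps 1, 3, 4, 5, 7, 8, 9, 10).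

Steps most likely to fail

Step 8. The seleniranium ion may be captured by the formyl-derived enol oxygen or by the dicarbonyl carbon instead of the ketone oxygen, or the enolised dicarbonyl unit may be degraded before cyclisation is complete. The fallback sets out from enaminone 17 (step 7 stopped before the buffered hydrolysis). In 17 the formyl group is masked as a vinylogous amide, so the ketone oxygen is the only oxygen nucleophile and the dicarbonyl carbon bears no hydrogen. PhSeCl in CH2Cl2 at −78 °C should give, by the same 5-endo closure, the cyclic vinylogous iminium chloride F1. Aqueous NaHCO3 hydrolyses this to selenide 19, where the route is rejoined (mCPBA, then i-Pr2NH, to 21).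

Step 3. Proton transfer from the more acidic product to unreacted enolate may cause epimerisation at C3 or migration of the alkene into conjugation. β-Hydride elimination from the palladium enolate, or sluggish coupling of the 1,1-disubstituted bromide, may also intervene. The fallback sets out from 3 and brings the side chain in as a ketone. 5-Oxohexanoic acid is ketalised (ethylene glycol, TsOH, then NaOH) to 4-(2-methyl-1,3-dioxolan-2-yl)butanoic acid F2 and converted with carbonyldiimidazole into its imidazolide F3. Lithium enolate 8 (2 equiv of LiN(SiMe3)2) is acylated with F3 to the β-keto lactone F4, which should settle as the trans isomer through its enol. Non-basic methylenation with the Zn/CH2Br2/TiCl4 reagent (Takai–Lombardo) then returns the route to 10.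

Step 7. Dehydrochlorination of the β,γ-unsaturated acid chloride to a vinylketene may lead to cycloadducts or to the conjugated acyl isomer; N-acylation and deformylation of 18 during hydrolysis are further risks. The fallback sets out from enamine 16 and brings in the ketone and formyl carbons as an isoxazole. 5-Bromo-2-methylpent-2-ene and NaNO2 give 4-methyl-1-nitropent-3-ene F5. Dehydration (PhNCO, catalytic Et3N) in the presence of 16 generates 4-methylpent-3-enenitrile oxide F6, which should add to the enamine to give the morpholinyl isoxazoline F7. Loss of morpholine on mild acid treatment gives the 3,4-disubstituted isoxazole F8. N–O cleavage with Mo(CO)6 in MeCN/H2O gives the primary enaminone F9, and aqueous AcOH hydrolysis returns the route to 18.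

Further compounds
F1 | step 8 | 4-{2-[5,5-dimethyl-4-(phenylselanyl)oxolan-2-ylidene]-2-substituted-ethylidene}morpholin-4-ium chloride, the O-cyclised vinylogous iminium salt of 17 (2R,3S in the ester chain) | C=C(CCCC1(C)OCCO1)[C@H](C(=O)OCOCC[Si](C)(C)C)[C@H](CC2OCCO2)C(C=[N+]3CCOCC3)=C4CC([Se]c5ccccc5)C(C)(C)O4.[Cl-]
F2 | step 3 | 4-(2-methyl-1,3-dioxolan-2-yl)butanoic acid | CC1(CCCC(=O)O)OCCO1
F3 | step 3 | 1-(imidazol-1-yl)-4-(2-methyl-1,3-dioxolan-2-yl)butan-1-one | CC1(CCCC(=O)n2ccnc2)OCCO1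
F4 | step 3 | (3R,4S)-4-(1,3-dioxolan-2-ylmethyl)-3-[4-(2-methyl-1,3-dioxolan-2-yl)butanoyl]oxan-2-one | O=C(CCCC1(C)OCCO1)[C@@H]2C(=O)OCC[C@H]2CC3OCCO3
F5 | step 7 | 4-methyl-1-nitropent-3-ene | CC(C)=CCC[N+](=O)[O-]
F6 | step 7 | 4-methylpent-3-enenitrile oxide | CC(C)=CCC#[N+][O-]
F7 | step 7 | SEM (2R,3R)-4-(1,3-dioxolan-2-yl)-3-[3-(3-methylbut-2-en-1-yl)-5-(morpholin-4-yl)-4,5-dihydro-1,2-oxazol-4-yl]-2-[5-(2-methyl-1,3-dioxolan-2-yl)pent-1-en-2-yl]butanoate (ring centres not defined) | C=C(CCCC1(C)OCCO1)[C@H](C(=O)OCOCC[Si](C)(C)C)[C@H](CC2OCCO2)C3C(N4CCOCC4)ON=C3CC=C(C)C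
F8 | step 7 | SEM (2R,3S)-4-(1,3-dioxolan-2-yl)-3-[3-(3-methylbut-2-en-1-yl)-1,2-oxazol-4-yl]-2-[5-(2-methyl-1,3-dioxolan-2-yl)pent-1-en-2-yl]butanoate | C=C(CCCC1(C)OCCO1)[C@H](C(=O)OCOCC[Si](C)(C)C)[C@H](CC2OCCO2)c3conc3CC=C(C)C
F9 | step 7 | SEM (2R,3S)-5-amino-3-(1,3-dioxolan-2-ylmethyl)-4-formyl-8-methyl-2-[5-(2-methyl-1,3-dioxolan-2-yl)pent-1-en-2-yl]nona-4,7-dienoate | C=C(CCCC1(C)OCCO1)[C@H](C(=O)OCOCC[Si](C)(C)C)[C@H](CC2OCCO2)C(C=O)=C(N)CC=C(C)C
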